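**Retrosynthetic overview**
- The only strategic cut is the C2–C3 σ-bond of the octacosanoyl chain (ester α-CH2 to the first CH2 of the linear C26 tail). It is made by an anodic decarboxylative radical cross-coupling (mixed Kolbe electrolysis).
- Enabling feature: C2 and C3 are unhindered sp3 methylenes. C2 sits on the ester carbonyl C1, and C3 heads an unbranched, heteroatom-free alkyl chain. There is no stereocentre nearby, and the only ring (the benzene ring) lies on the alkoxy side, separated from C1 by O–CH2–CH2. Each carbon can therefore carry a CO2H as a traceless handle and be released as a primary radical that resists over-oxidation.
- Meldrum's acid 1 and 2-phenylethanol 2 give mono(2-phenylethyl) malonate 3, which supplies C1–C2 and the alcohol part. Heptacosanoic acid 4 supplies C3–C28 after loss of its carboxyl carbon. The radicals 5 and 6 couple to the target 7.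
- No ring is formed in the route; the benzene ring is bought intact in 2.

Key step: step 2

Remark: the target has no stereocentre and no stereogenic double bond, so it is a single achiral compound and no stereocontrol is needed.

Step 1
Reactants: 1 Meldrum's acid (2,2-dimethyl-1,3-dioxane-4,6-dione); 2 2-phenylethanol
Product: 3 mono(2-phenylethyl) malonate [3-oxo-3-(2-phenylethoxy)propanoic acid]
Conditions: 1 (1.05 equiv), 2 (1.0 equiv), toluene, 100 °C, 4 h; NaHCO3 extraction, then acidification to pH 2
Reagents that add atoms: none
Why: Thermal alcoholysis of Meldrum's acid (ring-opening nucleophilic acyl substitution by the primary alcohol, then loss of acetone) should give the malonic half-ester selectively, because the freed carboxylic acid is not esterified under these neutral conditions; no stereocentre is formed.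

Step 2
Reactants: 3 mono(2-phenylethyl) malonate (5 equiv in total, fed slowly); 4 heptacosanoic acid (1 equiv)
Product: 7 2-phenylethyl octacosanoate, via hexacosyl radical 5 (not isolated), via 2-phenylethoxycarbonylmethyl radical 6 (not isolated)
Conditions: undivided cell, RVC(+)/RVC(−), rapid alternating polarity (50 ms), constant cell voltage, KOH (0.1 equiv), acetone (dilute in 4), 40 °C; 3 added by syringe pump until 4 is consumed
Reagents that add atoms: none
Why: Mixed Kolbe electrolysis (anodic decarboxylative radical cross-coupling): the carboxylates of 3 and 4 are each oxidised by one electron at the anode and lose CO2 to give the primary radicals 6 and 5, which should combine at the electrode surface to form the C2–C3 σ-bond of 7, while the acid protons are reduced to H2 at the counter-electrode. The closest known reaction type is the cross-Kolbe chain extension of fatty acids with dicarboxylic acid half-esters, together with the Brown–Walker coupling of malonic half-esters; the alternating-polarity variant in acetone is chosen so that no alcohol solvent can transesterify the 2-phenylethyl ester. No ring is closed and no stereocentre is created. The step needs cross-coupling over homo-coupling, radical coupling over further oxidation to carbocations (non-Kolbe products), and oxidation of carboxylate in preference to the arene. The substrate secures the last two: both radical centres are primary and unhindered, the α-ester radical 6 and the unstabilised alkyl radical 5 are both hard to oxidise further, and the only π-system is a non-activated monoalkylbenzene insulated from the reacting carbon by the ester and two CH2 groups. Cross-selectivity is handled by feeding the cheap half-ester 3 in excess, so that the limiting radical 5 should mostly meet 6; the homodimers (a polar succinate diester and a C52 alkane) differ enough in polarity from 7 to be removed by chromatography or crystallisation.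

**Compound list**
1 | Meldrum's acid (2,2-dimethyl-1,3-dioxane-4,6-dione) | CC1(C)OC(=O)CC(=O)O1 | starting material
2 | 2-phenylethanol | OCCc1ccccc1 | starting material
3 | mono(2-phenylethyl) malonate [3-oxo-3-(2-phenylethoxy)propanoic acid] | OC(=O)CC(=O)OCCc1ccccc1 | intermediate
4 | heptacosanoic acid | CCCCCCCCCCCCCCCCCCCCCCCCCCC(=O)O | starting material
5 | hexacosyl radical | CCCCCCCCCCCCCCCCCCCCCCCCC[CH2] | intermediate
6 | 2-phenylethoxycarbonylmethyl radical | [CH2]C(=O)OCCc1ccccc1 | intermediate
7 | 2-phenylethyl octacosanoate | CCCCCCCCCCCCCCCCCCCCCCCCCCCC(=O)OCCc1ccccc1 | target

**Total step count:** 2
**Longest linear sequence:** 2 steps (1/2 → 3 → 7)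

**Steps most likely to fail** (the route has only two steps, so both are ranked)

1. Step 2 (key step). Cross-selectivity may be lost: the more acidic half-ester 3 can monopolise the base and the anode, so that each acid homo-couples in turn instead of cross-coupling. The electrodes may also be fouled by the sparingly soluble C27 acid or the waxy product, and the arene may be oxidised at the anode. The fallback uses known chemistry and a different approach, a one-carbon homologation with 1,2-alkyl shift (Arndt–Eistert), in which the migrating C26 group forms the same C2–C3 bond. It sets out from heptacosanoic acid 4. Oxalyl chloride with catalytic DMF in CH2Cl2/toluene at 40 °C should give heptacosanoyl chloride F1. Diazomethane with Et3N as HCl scavenger in Et2O/THF at 0 °C should convert it into 1-diazooctacosan-2-one F2. Silver benzoate (cat.) and Et3N in THF at 50 °C, with an excess of 2-phenylethanol 2, should then trigger the Wolff rearrangement to hexacosylketene F3 (not isolated), which is trapped by 2. The fallback comes back to the route at the target 7.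

2. Step 1. The half-acid may decarboxylate thermally to the acetate ester on prolonged heating, or ring-opening may stay incomplete if heating is cut short. The fallback replaces the acylal opening by a protected-malonate esterification and sets out from 2-phenylethanol 2. Steglich esterification with commercial mono-tert-butyl malonate (CC(C)(C)OC(=O)CC(=O)O), DCC and catalytic DMAP in CH2Cl2 at 0 °C to rt should give tert-butyl 2-phenylethyl malonate F4. TFA in CH2Cl2 at rt should then cleave the tert-butyl ester; the primary 2-phenylethyl ester should survive. The fallback comes back to the route at half-ester 3.

**Further compounds**
F1 | step 2 | heptacosanoyl chloride | CCCCCCCCCCCCCCCCCCCCCCCCCCC(=O)Cl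
F2 | step 2 | 1-diazooctacosan-2-one | CCCCCCCCCCCCCCCCCCCCCCCCCCC(=O)C=[N+]=[N-]
F3 | step 2 | hexacosylketene (octacos-1-en-1-one) | CCCCCCCCCCCCCCCCCCCCCCCCCCC=C=O
F4 | step 1 | tert-butyl 2-phenylethyl malonate | CC(C)(C)OC(=O)CC(=O)OCCc1ccccc1
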